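The easy step comes first: on the candidate steps, one initiator places one free monomer in a chain and leaves one living end, and each propagation turnover of that end adds another until the transfer agent caps it. The count to carry is therefore c(monomer in chains) divided by the charged c(initiator), a kinetic chain length.

common to all: free monomer 0.050 M
- maple: transfer agent 5 mM; initiator 1.3 mM; run made earlier
- elm: transfer agent 5 mM; initiator 8.5 mM; run made earlier
- east: transfer agent 5.00 mM; initiator 1.5 mM; time 12 h
- south-east: transfer agent 5.00 mM; initiator 3.0 mM; time 12 h
- south: transfer agent 5.00 mM; initiator 6.0 mM; time 12 h
- west: transfer agent 5.00 mM; initiator 12 mM; time 12 h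

| run | time / h | monomer in chains / % | free monomer / % |
|---|---|---|---|
| maple | 0.833 | 1 | 100 |
| maple | 1.50 | 3 | 96 |
| maple | 2.50 | 4 | 94 |
| maple | 3.00 | 7 | 92 |
| maple | 4.00 | 6 | 94 |
| maple | 5.00 | 6 | 96 |
| maple | 6.00 | 6 | 92 |
| elm | 0.333 | 12 | 90 |
| elm | 1.00 | 18 | 81 |
| elm | 1.50 | 21 | 81 |
| elm | 2.50 | 27 | 74 |
| elm | 4.00 | 29 | 70 |
| elm | 5.00 | 31 | 62 |
| elm | 6.00 | 39 | 64 |

(each reading ± 2 percentage points)

- amount of monomer in chains at the end, in percent of the free monomer charged for east, south-east, south, west, in this order
- the shape of the row from first to last (rises all the way / rises, then falls / falls all the way / falls, then rises / hardly changes)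

- candidate steps: free monomer + initiator -> living end + monomer in chains; free monomer + living end -> monomer in chains + living end; living end + transfer agent -> dead chain; monomer in chains + initiator <-> isomer of the product + initiator
- "hardly changes" means that all values lie within two and a half points (for a concentration: within two and a half percent of the largest)

The floor starts at one turnover per initiator, but the elm run tightens it. Free monomer and monomer in chains sum to about the charge there, so chains are not seen to lose monomer, and elm's last two readings average a count of 2.06. The ceiling starts at the charge, a count of 4.17 for west. Elm's late growth is slower than its early growth, and a straight line from 2.50 h onward, carried to 12 h, overshoots while living ends and free monomer both fall. That line gives 3.50. This reckoning commits to the midpoint, 2.78 turnovers per initiator charged, and the same count is assumed for each flask. The row is then 8.34 %, 16.7 %, 33.4 % and 66.8 %, rising with the initiator.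

The forecast gives 7 %, 16 %, 30 % and 76 %, a row that rises all the way, “with propagation growing as the agent depletes”. Its counts run from 2.33 in east to 3.17 in west, inside the bracket.

The flasks give 9.19 %, 18.3 %, 35.7 % and 61.7 %, and the row rises all the way.

    free monomer + initiator → living end + monomer in chains (k = 0.0120 L mol⁻¹ s⁻¹)
    free monomer + living end → monomer in chains + living end, rate k2*[living end]*[free monomer] (k = 0.00230 L mol⁻¹ s⁻¹)
    living end + transfer agent → dead chain (kL = 0.00970 L mol⁻¹ s⁻¹)
    monomer in chains + initiator ⇌ isomer of the product + initiator, rate k4*[initiator]*[monomer in chains] forward; the back reaction follows from the equilibrium constant (K = 4.40, k = 0.0120 L mol⁻¹ s⁻¹)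

East holds a count of 3.06, above 2.78, while west holds 2.57, below it. At 12.0 h in east, capping gives the living end a half-life of 5.3 h, whereas propagation gives free monomer a half-life of 13 d. At that time, east still has 76 % of its charged transfer agent.

(The data were computed for substances that don't exist; noise was put on by code.)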